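Assumption: the target has no stereogenic element, because each biaryl axis ends in a locally symmetric 2,4,6-trihydroxyphenyl ring, so the route needs no stereocontrol.

## Structural features

The target (C30H22O15) is an achiral pentameric phlorotannin with five benzene rings, thirteen free phenols, two diaryl ethers and two biaryl bonds. Ring C is the hub and is hexasubstituted: C1 carries the ether oxygen to ring B, C2, C4 and C6 carry hydroxyls, and C3 and C5 carry rings D and D′ (2,4,6-trihydroxyphenyl); a mirror plane passes through C1 and C4. Ring B is 1,2,3,5-tetraoxygenated: B1–O–C1 (ring C), B2–O–ring A (a 3,5-dihydroxyphenyl group), B3–OH and B5–OH. Both biaryl bonds are tetra-ortho-oxygenated, and both ether oxygens sit on carbons flanked by two further oxygen-bearing carbons (C1 between C2 and C6; B2 between B1 and B3). The free polyphenol is air-sensitive, above all ring C, whose C1–O and C4–OH are para and can be oxidized to a quinone with loss of the aryl ether; all phenols except those made in the key step therefore stay masked as methyl ethers until the last step. The real difficulty is ring C: three hindered bonds (C3–D, C5–D′, C1–O) on one fully substituted, electron-rich ring, which coupling chemistry would have to make one by one. The feature exploited is that ring C, written as its triketo tautomer, is a cyclohexane-1,3,5-trione in which C3–C4–C5 is a 1,3-diarylacetone and C6–C1–C2 is an aryloxymalonyl unit, the sp3 carbons C1, C3 and C5 carrying exactly the three non-hydroxyl substituents. In one sentence: ring C is not coupled but created, by a twofold Claisen cyclocondensation of a 1,3-diarylacetone with an aryloxymalonate that closes the central benzene ring with all six substituents in place.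

## Logic of the disconnections

20 ⇒ 19. The ten O–CH3 bonds on rings A, B, D and D′ are cut. Methyl ethers are the smallest masks, they survive strong base at high temperature (needed for the key step), and every building block is commercial in this form. The gain is that all earlier intermediates are stable and chromatographable. The demand is one global ether cleavage that leaves the two diaryl ethers and the two biaryl bonds alone.

19 ⇒ 8 + 17 (key disconnection). Ring C is opened at C2–C3 and C5–C6. C3–C4–C5 goes to 8, whose carbonyl becomes C4–OH and whose two α-carbons already carry rings D and D′; C6–C1–C2 goes to 17, whose ester carbons become C2–OH and C6–OH and whose central carbon already carries the O–B1 ether. The gain is large: neither tetra-ortho-substituted biaryl bond nor the most hindered diaryl ether has to be made by coupling, since they are present in 8 and 17 as benzylic C–C bonds and an alkyl aryl ether, and the hexasubstituted ring is traded for two acyclic pieces of equal size. The demand is two C-acylations of benzylic enolate carbons (not O-acylations) followed by aromatization; the symmetry of 8 removes any regiochemical question.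

8 ⇒ 7 ⇒ 1 + 2. After adjusting the oxidation level (ketone from secondary alcohol), the two CH2–aryl bonds are cut. The three-carbon unit is 2, a 1,3-bis-electrophile with the oxygen already on the central carbon; the nucleophile is 1, metalated at the position between two methoxy groups. The gain is that the 1,3-diaryl C3 unit comes in one operation from two bulk chemicals. The demand is that both electrophilic ends of 2 react with the aryl nucleophile in sequence.

17 ⇒ 15 + 16. The O–C(sp3) bond between the B1 oxygen and the malonyl carbon is cut. This is the bond that becomes the C1–O–B1 ether of the target, and here it is a simple phenoxide alkylation. The demand is substitution at carbon of 16 without transfer of chlorine to the electron-rich ring.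

15 ⇒ 14 ⇒ 12 + 13. After removing a benzyl group from the B1 oxygen, the O–C bond to ring A is cut, leaving the oxygen on ring B. Ring A then arrives as an aryl iodide without ortho substituents, so all steric demand lies on the phenol side. The demand is a C–O coupling that tolerates a di-ortho-substituted, electron-rich phenol.

12 ⇒ 10 ⇒ 9. The B2 oxygen is traced back to a formyl carbon (C–C to C–O exchange with aryl migration), and the benzyl group to a free phenol. This maps ring B onto commercial 9, in which B1 is the free hydroxyl, B2 the formyl-bearing carbon, and B3/B5 the two methoxy groups. The demand is clean aryl (not hydride) migration in the oxidation.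

## Other disconnections considered

Alternative 1: the first plan that comes to mind cuts the two biaryl bonds C3–D and C5–D′ last. It would make both by a twofold Suzuki–Miyaura coupling of the dibromide A1 (ring C with the ring A/B ether and three methoxy groups in place) with (2,4,6-trimethoxyphenyl)boronic acid A2, giving the permethyl ether A3 for demethylation. Each coupling would create a tetra-ortho-oxygenated biaryl at a bromide flanked by two methoxy groups on a hexasubstituted, electron-rich ring, where oxidative addition and reductive elimination are both slow. A2 is a 2,6-dioxygenated boronic acid of the kind that protodeboronates quickly under basic coupling conditions. A1 would also need an Ullmann coupling between two di-ortho-substituted partners at C1 and a regiocontrolled hexafunctionalization of ring C beforehand. The chosen plan makes none of these three bonds by coupling and reaches the same skeleton in fewer steps.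

Alternative 2: a tandem aryne cut removes C3–D, C5–D′ and C4–O in one operation. Tribromide A4 would undergo Mg/Br exchange at the central bromine and lose magnesium halide to an aryne at C3–C4. Addition of 4 would relay the magnesium to C4, a second aryne would form at C4–C5, and oxidation of the resulting 2,6-diarylphenyl Grignard reagent would give phenol A5. The weak point is mechanistic: the first aryne is flanked by the C2 methoxy group and the C5 bromine, which polarize the triple bond in opposite senses. The methoxy group, the stronger inductive director, steers the aryl nucleophile to C4 (away from itself), which would end the relay instead of handing over to the second aryne. A5 would in addition still need selective unmasking of the C1 oxygen among three adjacent methoxy groups and a hindered diaryl ether formation.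

Alternative 3: a direct twofold C–H arylation would start from 2,6-dimethoxy-1,4-benzoquinone A6 as ring C. Oxidative or acid-promoted union with 1 at C3 and C5 (no pre-functionalization) would give the diarylquinone A7, followed by reduction and O-arylation of the C1 hydroxyl. In A6 the C–H carbons are the α-carbons of two vinylogous esters and are therefore the electron-rich positions. An arene nucleophile is expected to attack the methoxy-bearing carbons by addition–elimination instead, which would place the aryl groups on the wrong atoms. A radical variant would require a di-ortho-substituted aryl radical to add twice next to methoxy groups. Even if A7 were reached, the C1 ether would remain a late coupling between a phenol flanked by two methoxy groups and a di-ortho-substituted partner, the very bond the chosen plan forms as a simple alkylation.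

Key step: step 8

## Steps

Step 1
Reactants: 1 1,3,5-trimethoxybenzene; 2 (±)-epichlorohydrin [2-(chloromethyl)oxirane]
Product: 7 1,3-bis(2,4,6-trimethoxyphenyl)propan-2-ol, via 2,4,6-trimethoxyphenyllithium 3 (not isolated), via (2,4,6-trimethoxyphenyl)magnesium bromide 4 (not isolated), via bromomagnesium chlorohydrin alkoxide 5 (not isolated), via 2-(2,4,6-trimethoxybenzyl)oxirane 6 (not isolated)
Conditions: 1 (2.4 equiv), n-BuLi, TMEDA, THF, 0 °C → rt; MgBr2·OEt2, 0 °C; CuI (10 mol%), 2 (1.0 equiv), −30 → 45 °C; aq NH4Cl
Reagents that add atoms: none
Why: Directed ortho-metalation of 1 between two methoxy groups gives 3, which is transmetalated to 4; CuI-catalysed epoxide opening at the CH2 terminus of 2 gives 5, which closes to 6 on warming, and a second equivalent of 4 opens 6 at its terminal carbon. Both aryl–CH2 bonds should thus form in one flask, and 7 is achiral.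

Step 2
Reactants: 7 1,3-bis(2,4,6-trimethoxyphenyl)propan-2-ol
Product: 8 1,3-bis(2,4,6-trimethoxyphenyl)propan-2-one
Conditions: Dess–Martin periodinane, CH2Cl2, rt
Reagents that add atoms: none
Why: Dess–Martin oxidation of a secondary alcohol under neutral conditions; the electron-rich rings and the benzylic positions should not be touched.

Step 3
Reactants: 9 2-hydroxy-4,6-dimethoxybenzaldehyde
Product: 10 2-(benzyloxy)-4,6-dimethoxybenzaldehyde
Conditions: BnBr, K2CO3, DMF, 50 °C
Reagents that add atoms: benzyl bromide, BrCc1ccccc1
Why: Williamson etherification; the benzyl group masks the oxygen that will later carry the malonyl carbon (B1) and is orthogonal to the methyl ethers.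

Step 4
Reactants: 10 2-(benzyloxy)-4,6-dimethoxybenzaldehyde
Product: 12 2-(benzyloxy)-4,6-dimethoxyphenol, via 2-(benzyloxy)-4,6-dimethoxyphenyl formate 11 (not isolated)
Conditions: mCPBA, CH2Cl2, 0 °C → rt; then K2CO3 (cat.), MeOH, rt
Reagents that add atoms: mCPBA (3-chloroperoxybenzoic acid), OOC(=O)c1cccc(Cl)c1
Why: Baeyer–Villiger (Dakin-type) oxidation: the electron-rich, di-ortho-oxygenated aryl group should migrate in preference to hydrogen to give formate 11, which mild methanolysis cleaves to 12; the formyl carbon is thereby replaced by the B2 oxygen.

Step 5
Reactants: 12 2-(benzyloxy)-4,6-dimethoxyphenol; 13 1-iodo-3,5-dimethoxybenzene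
Product: 14 1-(benzyloxy)-2-(3,5-dimethoxyphenoxy)-3,5-dimethoxybenzene
Conditions: CuI (10 mol%), picolinic acid (20 mol%), K3PO4, DMSO, 90 °C
Reagents that add atoms: none
Why: Ullmann-type diaryl ether synthesis with a CuI/picolinic acid catalyst, a system suited to di-ortho-substituted phenols; the aryl iodide has no ortho substituent, so the hindrance lies only on the nucleophile.

Step 6
Reactants: 14 1-(benzyloxy)-2-(3,5-dimethoxyphenoxy)-3,5-dimethoxybenzene
Product: 15 2-(3,5-dimethoxyphenoxy)-3,5-dimethoxyphenol
Conditions: H2 (1 atm), Pd/C (10%), EtOAc–MeOH, rt
Reagents that add atoms: none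
Why: Hydrogenolysis of the benzyl ether over palladium on carbon; methyl ethers and the diaryl ether are inert.

Step 7
Reactants: 15 2-(3,5-dimethoxyphenoxy)-3,5-dimethoxyphenol; 16 dimethyl 2-chloropropanedioate (dimethyl chloromalonate)
Product: 17 dimethyl 2-[2-(3,5-dimethoxyphenoxy)-3,5-dimethoxyphenoxy]propanedioate
Conditions: K2CO3, acetone, reflux
Reagents that add atoms: none
Why: Williamson O-alkylation of the phenoxide with an α-halomalonate (SN2 at an activated secondary carbon); the future C1–O–B1 ether is thereby built as an alkyl aryl ether before ring C exists.

Step 8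
Reactants: 8 1,3-bis(2,4,6-trimethoxyphenyl)propan-2-one; 17 dimethyl 2-[2-(3,5-dimethoxyphenoxy)-3,5-dimethoxyphenoxy]propanedioate
Product: 19 2-[2-(3,5-dimethoxyphenoxy)-3,5-dimethoxyphenoxy]-4,6-bis(2,4,6-trimethoxyphenyl)benzene-1,3,5-triol, via open-chain triketo ester 18 (not isolated)
Conditions: NaH (3.5 equiv), diglyme, rt → 150 °C, N2 sweep (−MeOH); then 1 M HCl, 0 °C
Reagents that add atoms: none
Why: Twofold Claisen (Claisen–Dieckmann) cyclocondensation, the classical phloroglucinol synthesis from a ketone with two activated α-methylene groups and a malonic diester, applied here to a 1,3-diarylacetone. NaH converts 17 into its sodium enolate and 8 into its benzylic enolate; on heating the malonate enolate expels methoxide (E1cB) to an (aryloxy)(methoxycarbonyl)ketene, which is C-acylated by the enolate of 8 to give 18 as its β-dicarbonyl anion. Loss of methoxide from the remaining ester and attack of the other benzylic enolate carbon (C5) on that carbonyl carbon (C6) closes ring C in a 6-(enolendo)-exo-trig Dieckmann mode (exo-dig if the ester has first collapsed to the ketene). The resulting cyclohexane-1,3,5-trione carries an enolizable hydrogen on each of C1, C3 and C5 and should tautomerize at once to the benzene-1,3,5-triol, held as its sodium phenoxide, which makes the sequence irreversible. No stereocentre is formed, and the labile centres of 18 vanish on aromatization. The selectivity needed is C- over O-acylation: O-acyl enol esters and the lactone from O-closure remain acyl donors that the NaOMe generated in the flask can reopen, whereas only C,C-closure reaches an aromatic anion, so equilibration should drain into 19. Regiochemistry is not an issue because 8 is symmetric and, after the first acylation, only one CH2 remains to close the ring. Self-condensation of 17 cannot aromatize because its α-carbon carries the aryloxy group.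

Step 9
Reactants: 19 2-[2-(3,5-dimethoxyphenoxy)-3,5-dimethoxyphenoxy]-4,6-bis(2,4,6-trimethoxyphenyl)benzene-1,3,5-triol
Product: 20 2-[2-(3,5-dihydroxyphenoxy)-3,5-dihydroxyphenoxy]-4,6-bis(2,4,6-trihydroxyphenyl)benzene-1,3,5-triol (CNP0228669.0)
Conditions: BBr3 (20 equiv), CH2Cl2, −78 °C → rt; MeOH, then degassed H2O, 0 °C
Reagents that add atoms: none
Why: Lewis acid cleavage of aryl methyl ethers: BBr3 coordinates each methoxy oxygen and bromide removes the methyl group by SN2. Diaryl ethers and biaryl bonds have no such pathway, and the three free hydroxyls of ring C are only borylated and released on hydrolysis.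

## Compound list

1 | 1,3,5-trimethoxybenzene | COc1cc(OC)cc(OC)c1 | starting material
2 | (±)-epichlorohydrin | ClCC1CO1 | starting material
3 | 2,4,6-trimethoxyphenyllithium | [Li]c1c(OC)cc(OC)cc1OC | intermediate (not isolated)
4 | (2,4,6-trimethoxyphenyl)magnesium bromide | Br[Mg]c1c(OC)cc(OC)cc1OC | intermediate (not isolated)
5 | bromomagnesium 1-chloro-3-(2,4,6-trimethoxyphenyl)propan-2-olate (racemic) | COc1cc(OC)c(CC(CCl)O[Mg]Br)c(OC)c1 | intermediate (not isolated)
6 | 2-(2,4,6-trimethoxybenzyl)oxirane (racemic) | COc1cc(OC)c(CC2CO2)c(OC)c1 | intermediate (not isolated)
7 | 1,3-bis(2,4,6-trimethoxyphenyl)propan-2-ol | COc1cc(OC)c(CC(O)Cc2c(OC)cc(OC)cc2OC)c(OC)c1 | intermediate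
8 | 1,3-bis(2,4,6-trimethoxyphenyl)propan-2-one | COc1cc(OC)c(CC(=O)Cc2c(OC)cc(OC)cc2OC)c(OC)c1 | intermediate
9 | 2-hydroxy-4,6-dimethoxybenzaldehyde | COc1cc(O)c(C=O)c(OC)c1 | starting material
10 | 2-(benzyloxy)-4,6-dimethoxybenzaldehyde | COc1cc(OCc2ccccc2)c(C=O)c(OC)c1 | intermediate
11 | 2-(benzyloxy)-4,6-dimethoxyphenyl formate | COc1cc(OCc2ccccc2)c(OC=O)c(OC)c1 | intermediate (not isolated)
12 | 2-(benzyloxy)-4,6-dimethoxyphenol | COc1cc(OCc2ccccc2)c(O)c(OC)c1 | intermediate
13 | 1-iodo-3,5-dimethoxybenzene | COc1cc(I)cc(OC)c1 | starting material
14 | 1-(benzyloxy)-2-(3,5-dimethoxyphenoxy)-3,5-dimethoxybenzene | COc1cc(OC)cc(Oc2c(OC)cc(OC)cc2OCc2ccccc2)c1 | intermediate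
15 | 2-(3,5-dimethoxyphenoxy)-3,5-dimethoxyphenol | COc1cc(OC)cc(Oc2c(O)cc(OC)cc2OC)c1 | intermediate
16 | dimethyl 2-chloropropanedioate | COC(=O)C(Cl)C(=O)OC | starting material
17 | dimethyl 2-[2-(3,5-dimethoxyphenoxy)-3,5-dimethoxyphenoxy]propanedioate | COC(=O)C(Oc1cc(OC)cc(OC)c1Oc1cc(OC)cc(OC)c1)C(=O)OC | intermediate
18 | methyl 2-[2-(3,5-dimethoxyphenoxy)-3,5-dimethoxyphenoxy]-3,5-dioxo-4,6-bis(2,4,6-trimethoxyphenyl)hexanoate (configurationally labile, present as its sodium enolate) | COC(=O)C(Oc1cc(OC)cc(OC)c1Oc1cc(OC)cc(OC)c1)C(=O)C(c1c(OC)cc(OC)cc1OC)C(=O)Cc1c(OC)cc(OC)cc1OC | intermediate (not isolated)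
19 | 2-[2-(3,5-dimethoxyphenoxy)-3,5-dimethoxyphenoxy]-4,6-bis(2,4,6-trimethoxyphenyl)benzene-1,3,5-triol | Oc1c(Oc2cc(OC)cc(OC)c2Oc2cc(OC)cc(OC)c2)c(O)c(-c2c(OC)cc(OC)cc2OC)c(O)c1-c1c(OC)cc(OC)cc1OC | intermediate
20 | 2-[2-(3,5-dihydroxyphenoxy)-3,5-dihydroxyphenoxy]-4,6-bis(2,4,6-trihydroxyphenyl)benzene-1,3,5-triol (CNP0228669.0) | Oc1cc(O)cc(Oc2c(O)cc(O)cc2Oc2c(O)c(-c3c(O)cc(O)cc3O)c(O)c(-c3c(O)cc(O)cc3O)c2O)c1 | target

## Step count and least certain steps

Total step count: 9. Longest linear sequence: 7 steps (steps 3, 4, 5, 6, 7, 8, 9); the ketone arm (steps 1, 2) joins at step 8.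

Key step 8. The enolate of 17 is several pK units more acidic than 8, so the intermolecular C-acylation depends on thermal release of the ketene from the malonate enolate and may be slow. Kinetic O-acylation and O-closure to a lactone may hold material back if reopening by methoxide is sluggish. Both acylations take place at a carbon bearing a di-ortho-methoxy aryl group and may be retarded sterically. Retro-Claisen fragmentation of the open-chain intermediate competes with ring closure. The fallback keeps the goal of building ring C but changes the bond set to a 3 + 2 + 1 assembly in which every intermolecular step is acidity-matched. It sets out from 15 and 8. Phenol 15 is alkylated with methyl bromoacetate (K2CO3, acetone) to methyl 2-[2-(3,5-dimethoxyphenoxy)-3,5-dimethoxyphenoxy]acetate F1. A crossed Claisen condensation of the sodium enolate of 8 with F1 (NaH, THF, reflux) gives 1-[2-(3,5-dimethoxyphenoxy)-3,5-dimethoxyphenoxy]-3,5-bis(2,4,6-trimethoxyphenyl)pentane-2,4-dione F2. The terminal dianion of F2 (excess LDA, THF, −78 → 0 °C), formed at the aryloxymethylene carbon, is carboxylated with dimethyl carbonate to give 18 in the flask. Warming with NaOMe effects the Dieckmann closure, and the fallback comes back to the route at 19.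

Step 1. The second arylation needs the magnesium chlorohydrinate 5 to close to epoxide 6 in the presence of magnesium halides. The sequence may stall after the first addition, or the epoxide may undergo Lewis acid-induced rearrangement to a carbonyl compound before it is opened. The fallback sets out from 1. The Grignard reagent 4 is generated as before and used in a CuI-catalysed double allylic substitution on 3-chloro-2-(chloromethyl)prop-1-ene to give 2,2′-(2-methylidenepropane-1,3-diyl)bis(1,3,5-trimethoxybenzene) F3. Lemieux–Johnson cleavage of the 1,1-disubstituted alkene (OsO4 cat., NaIO4, 2,6-lutidine, dioxane–water) then gives the ketone, so the fallback comes back at 8 and bypasses 7.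

Step 5. The phenoxide of 12 is di-ortho-substituted and very electron-rich. C–O reductive elimination at copper may be slow, and oxidative degradation of the phenoxide or hydrodeiodination of 13 may consume the partners. The fallback replaces copper catalysis by metal-free ligand coupling at trivalent iodine. It sets out from 12, with 13 and 1 as sources of the arylating agent. Oxidation of 13 with mCPBA and TsOH·H2O and trapping with 1 gives (3,5-dimethoxyphenyl)(2,4,6-trimethoxyphenyl)iodonium 4-methylbenzenesulfonate F4. Treatment of 12 with KOtBu and F4 in THF at rt should transfer the 3,5-dimethoxyphenyl group selectively, the trimethoxyphenyl ligand acting as the non-transferred group, and the fallback comes back at 14.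

Step 7. Halophilic attack of the electron-rich phenoxide on 16 (chlorine transfer to ring B) or a second alkylation of the acidic product may compete with O-alkylation. The fallback changes the bond-forming event from substitution to carbenoid O–H insertion: 15 is treated with dimethyl diazomalonate and Rh2(OAc)4 (1 mol%) in CH2Cl2 or benzene, losing N2. It sets out from 15 and comes back at 17 without passing through any new isolable compound.

Step 9. Ten ether cleavages must all go to completion. Partial demethylation, ring bromination by traces of bromine, and air oxidation of the free polyphenol during aqueous work-up (ring C is the most exposed) are the likely losses, and the polar product is hard to purify directly. The fallback changes the endgame to deprotect, derivatize, purify, release. It sets out from 19. After BBr3 treatment and evaporation, the crude material is acetylated in the same flask (Ac2O, pyridine, DMAP) to the tridecaacetate of the target F5, which is stable to air and can be purified on silica and separated from incompletely demethylated material. Deacetylation under argon (K2CO3, degassed MeOH, then acidification) releases the polyphenol, and the fallback comes back at 20.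

## Further compounds

F1 | step 8 | methyl 2-[2-(3,5-dimethoxyphenoxy)-3,5-dimethoxyphenoxy]acetate | COC(=O)COc1cc(OC)cc(OC)c1Oc1cc(OC)cc(OC)c1
F2 | step 8 | 1-[2-(3,5-dimethoxyphenoxy)-3,5-dimethoxyphenoxy]-3,5-bis(2,4,6-trimethoxyphenyl)pentane-2,4-dione | COc1cc(OC)cc(Oc2c(OC)cc(OC)cc2OCC(=O)C(c2c(OC)cc(OC)cc2OC)C(=O)Cc2c(OC)cc(OC)cc2OC)c1
F3 | step 1 | 2,2′-(2-methylidenepropane-1,3-diyl)bis(1,3,5-trimethoxybenzene) | COc1cc(OC)c(CC(=C)Cc2c(OC)cc(OC)cc2OC)c(OC)c1
F4 | step 5 | (3,5-dimethoxyphenyl)(2,4,6-trimethoxyphenyl)iodonium 4-methylbenzenesulfonate | COc1cc(OC)cc([I+]c2c(OC)cc(OC)cc2OC)c1.Cc1ccc(cc1)S(=O)(=O)[O-]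
F0 | step 7 | none | none
F5 | step 9 | tridecaacetate of 2-[2-(3,5-dihydroxyphenoxy)-3,5-dihydroxyphenoxy]-4,6-bis(2,4,6-trihydroxyphenyl)benzene-1,3,5-triol | CC(=O)Oc1cc(OC(C)=O)cc(Oc2c(OC(C)=O)cc(OC(C)=O)cc2Oc2c(OC(C)=O)c(-c3c(OC(C)=O)cc(OC(C)=O)cc3OC(C)=O)c(OC(C)=O)c(-c3c(OC(C)=O)cc(OC(C)=O)cc3OC(C)=O)c2OC(C)=O)c1
A1 | alternative 1 | 1,5-dibromo-3-[2-(3,5-dimethoxyphenoxy)-3,5-dimethoxyphenoxy]-2,4,6-trimethoxybenzene | COc1c(Br)c(OC)c(Br)c(OC)c1Oc1cc(OC)cc(OC)c1Oc1cc(OC)cc(OC)c1
A2 | alternative 1 | (2,4,6-trimethoxyphenyl)boronic acid | COc1cc(OC)c(B(O)O)c(OC)c1
A3 | alternative 1 | tridecamethyl ether of the target | COc1cc(OC)cc(Oc2c(OC)cc(OC)cc2Oc2c(OC)c(-c3c(OC)cc(OC)cc3OC)c(OC)c(-c3c(OC)cc(OC)cc3OC)c2OC)c1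
A4 | alternative 2 | 1,2,3-tribromo-4,5,6-trimethoxybenzene | COc1c(OC)c(OC)c(Br)c(Br)c1Br
A5 | alternative 2 | 3,4,5-trimethoxy-2,6-bis(2,4,6-trimethoxyphenyl)phenol | COc1c(OC)c(-c2c(OC)cc(OC)cc2OC)c(O)c(-c2c(OC)cc(OC)cc2OC)c1OC
A6 | alternative 3 | 2,6-dimethoxy-1,4-benzoquinone | COC1=CC(=O)C=C(OC)C1=O
A7 | alternative 3 | 2,6-dimethoxy-3,5-bis(2,4,6-trimethoxyphenyl)-1,4-benzoquinone | COC1=C(c2c(OC)cc(OC)cc2OC)C(=O)C(c2c(OC)cc(OC)cc2OC)=C(OC)C1=O
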